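# Proposed synthesis of (2R,3R)-3,5-dihydroxy-2-(3-hydroxy-4-methoxyphenyl)-7-methoxy-6-(3-methylbut-2-enyl)chroman-4-one (CNP0146895.1)

## Analysis of the target

The target is a 2,3-trans dihydroflavonol. Benzo ring A is fused to the oxygen heterocycle ring C (O1, C2, C3, C4, C4a, C8a), and aryl ring B sits on C2. Ring A is substituted at every position except C8: a hydroxyl on C5 (hydrogen-bonded to the C4 carbonyl), a prenyl group on C6 and a methoxy group on C7. Ring B carries 3′-OH and 4′-OMe, and C3 carries a secondary hydroxyl. The two stereocentres, C2 (R) and C3 (R), are contiguous and trans, which in an open-chain precursor corresponds to an anti arrangement of the benzylic oxygen and the C3 oxygen. The sensitive elements are the β-aryloxy ketone and the prenyl group. Base enolises the ketone at C3 and can open ring C by β-elimination of the aryloxide, which destroys both stereocentres. The prenyl group rules out hydrogenolysis and can cyclise onto the C5 hydroxyl in strong acid. The difficulty lies in the regiochemistry of the pentasubstituted ring A and in bringing two oxygenated stereocentres next to a ketone without exposing them to epimerising conditions. The strategy rests on the fact that the adjacent ring A carbons C8a and C4a carry O1 and the C4 carbonyl. One aryne can take up this ortho oxygen/acyl pair in a single operation, and the C5 oxygen beside C4a fixes the orientation.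

## Retrosynthetic reasoning

**Target 30 back to 28 (through 29).** No skeletal bond is cut. The three hydroxyls of 30 are masked in 28 as a phenolic methoxymethyl ether on C5 and allyl ethers on C3 and C3′. These groups are chosen backwards from the ring closure: they must survive an alkoxide, fluoride and an aryl anion, must not migrate to a neighbouring alkoxide, and must come off without hydrogenation or base. Isomerising both allyl ethers to propenyl ethers (29) lets one mild acid treatment free all three hydroxyls.

**28 back to hydroxy ester 24 and silyl triflate 15.** The bonds O1–C8a and C4–C4a are cut. They are the only links between ring A and the C2–C3 unit and lie on adjacent aromatic carbons, so one aryne (26) can form both. The cut separates an arene that holds every regiochemical question from a three-carbon chain that holds every stereochemical one, and the stereocentres are never created beside the ketone. The forward step must add oxygen at C8a and not at C4a, and the aryl anion 27 must be acylated rather than protonated. Two choices follow. The nucleophile is the preformed alkoxide 25, because a neutral hydroxyl would hand its own proton to the aryl anion. The C3 oxygen is an allyl ether and not a silyl ether, because a silyl group would migrate to the vicinal alkoxide and is fluoride-labile.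

**24 back to adduct 23, then to thioimide 21 and aldehyde 17.** The bond between the two stereocentres is cut by an aldol disconnection. This sets both centres in one step and leaves exactly the differentiation the ring closure needs: a free benzylic hydroxyl and an etherified α-oxygen. The forward reaction must be anti-selective and enantioselective; the titanium enolate 22 of an auxiliary-bearing glycolate serves, and mild methanolysis then gives the ester.

**21 back to auxiliary 18 and acid 19 (through chloride 20); 17 back to 16.** These are an N-acylation and a phenol allylation. Nothing is gained beyond access from purchasable materials.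

**15 back to silyl carbamate 13 (through phenol 14), then to carbamate 9 and phenol 8.** The aryl–silicon bond is cut, and the triflate oxygen is traced to a carbamate oxygen. The carbamate first directs lithiation to the neighbouring carbon and is then exchanged for triflate. The forward step must metalate the position between the carbamate and the methoxymethyl ether, not the one between the carbamate and the methoxy group.

**8 back to silyl ether 7, then to 3 and prenyl bromide 4 (through 5 and 6).** The aryl–prenyl bond is cut. The carbon between the methoxymethoxy and methoxy groups is the most readily lithiated position of 3, while the bulky silyl ether shields its own neighbours. Copper then delivers the prenyl group without allylic transposition.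

**3 back to 2 and 1.** The two equivalent hydroxyls of 1 are differentiated, one as a bulky silyl ether (a placeholder for the later triflate oxygen) and one as the methoxymethyl ether (the later C5 oxygen).

## Alternatives that were turned down

**Alternative 1:** Ring A is built last by cutting C4a–C5 and C7–C8.
- **Disconnection.** Ring C arrives as the enantioenriched dihydropyranone A3, (2S)-2-[4-methoxy-3-(methoxymethoxy)phenyl]-6-methyl-2,3-dihydro-4H-pyran-4-one. Its enol-ether carbon becomes C4a and its methyl group becomes C8. The other three ring A carbons come from the dichloride A2, 2-(3-methylbut-2-enyl)propanedioyl dichloride.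
- **Forward key step.** A hindered pyridine base promotes acylation of A3 at the enol-ether carbon and then at the methyl carbon. The new ring aromatises to the 5,7-diol A1, (2S)-5,7-dihydroxy-2-[4-methoxy-3-(methoxymethoxy)phenyl]-6-(3-methylbut-2-enyl)chroman-4-one.
- **For.** The prenyl group sits on the central carbon of A2 and lands on C6 by construction, with no directed metalation. The C2 centre can come from an asymmetric hetero-Diels–Alder route to A3.
- **Against.** A1 has no C3 oxygen and two free phenols. The route still needs selective O-methylation at C7 and a trans-selective C3 hydroxylation through a flavanone enolate. That enolate is the species that opens ring C and racemises C2, and the oxidant must spare the prenyl alkene. The double C-acylation must also beat O-acylation and self-condensation of A2.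
- **Comparison.** Alternative 1 is stronger on ring A regiochemistry, which it assembles rather than negotiates among three directing groups. The chosen strategy offers both stereocentres and the C3 oxygen ready-made in 24, the correct methylation pattern from the start in 15, and an endgame of deprotections only.

**Alternative 2:** The C3–C4 bond is cut.
- **Disconnection.** Both bonds to O1 already exist in the dialdehyde A5, 2-{(1R)-1-[4-methoxy-3-(methoxymethoxy)phenyl]-2-oxoethoxy}-4-methoxy-6-(methoxymethoxy)-5-(3-methylbut-2-enyl)benzaldehyde.
- **Forward key step.** A divalent samarium reductant turns the aromatic aldehyde into a ketyl, which adds to the aliphatic aldehyde. Ring C closes as the diol A4, (2R,3S,4S)-7-methoxy-5-(methoxymethoxy)-2-[4-methoxy-3-(methoxymethoxy)phenyl]-6-(3-methylbut-2-enyl)chromane-3,4-diol.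
- **For.** Ketyl–carbonyl pinacol cyclisations are established, the medium is neutral, and C3 is set from C2 under substrate control without an auxiliary.
- **Against.** The only source of absolute configuration is the C2 carbon of A5, which bears an aryl group, an aryloxy group and a formyl group and is therefore very easily enolised. A4 is at the wrong oxidation level, so the benzylic C4 hydroxyl must be oxidised selectively beside the C3 hydroxyl without over-oxidation. Ring A needs the same substitution pattern plus a formyl group.
- **Comparison.** Alternative 2 is stronger in that its key step is of a known type, whereas the aryne annulation is not. The chosen strategy offers configurationally robust stereocentres (an α-alkoxy ester, not an α-aryl aldehyde), the ketone at the right oxidation level directly, and fewer steps after ring closure.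

**Alternative 3:** Both bonds to C4 are cut and the carbonyl carbon comes from carbon monoxide A8.
- **Disconnection.** The precursor is the aryl ether A7, tributyl{(1S,2R)-2-[2-iodo-5-methoxy-3-(methoxymethoxy)-4-(3-methylbut-2-enyl)phenoxy]-1-(methoxymethoxy)-2-[4-methoxy-3-(methoxymethoxy)phenyl]ethyl}stannane. It has iodine on C4a and tin on the oxygen-bearing C3.
- **Forward key step.** A zerovalent palladium catalyst inserts into the C4a–I bond and A8 inserts to give an aroyl–palladium species. Copper-assisted transfer of the α-alkoxyalkyl group from tin with retention closes ring C as A6, (2R,3R)-7-methoxy-3,5-bis(methoxymethoxy)-2-[4-methoxy-3-(methoxymethoxy)phenyl]-6-(3-methylbut-2-enyl)chroman-4-one.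
- **For.** The conditions are neutral, the enolisable ketone appears only at the end, and the carbonylative Stille coupling is a known reaction type.
- **Against.** A secondary sp3 stannane transmetalates slowly, so direct coupling to a five-membered ring or loss of tin competes. The metal-bearing carbon has a β-aryloxy group (O1), and β-elimination would destroy both stereocentres. The stannane centre must itself be made stereoselectively, in practice from the same labile α-aryloxy aldehyde type as in Alternative 2. Stoichiometric tin and a toxic gas are required.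
- **Comparison.** On convergence the two are equal, and Alternative 3 has the better-precedented bond-forming step. The chosen strategy offers a much simpler stereochemical supply (one aldol), no tin, and a ring A partner, 15, made by routine phenol chemistry.

Key step: step 12

Assumption (step 10): the facial sense of the titanium anti-glycolate aldol is assigned from the sulfur-chelated enolate model stated in that step; should it prove opposite, the (R)-configured auxiliary is used and nothing else changes.

Assumption (step 9): 2-(allyloxy)acetic acid is taken as a purchasable starting material.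

## Route

Step 1
Reactants: 1 5-methoxyresorcinol (5-methoxybenzene-1,3-diol)
Product: 2 3-methoxy-5-(triisopropylsilyloxy)phenol
Conditions: TIPSCl (0.9 equiv), imidazole, DMF, 0 °C → rt
Reagents that add atoms: triisopropylsilyl chloride, CC(C)[Si](Cl)(C(C)C)C(C)C
Why: Statistical monosilylation of a symmetrical resorcinol, with a deficit of silyl chloride and recovery of unreacted 1 favouring the mono-ether; the bulky TIPS group is chosen because it does not direct lithiation and shields the ring positions beside it in step 3.

Step 2
Reactants: 2 3-methoxy-5-(triisopropylsilyloxy)phenol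
Product: 3 triisopropyl[3-methoxy-5-(methoxymethoxy)phenoxy]silane
Conditions: MOMCl, i-Pr2NEt, CH2Cl2, 0 °C → rt
Reagents that add atoms: chloromethyl methyl ether, COCCl
Why: Williamson-type acetalisation of the remaining phenol under amine base; the MOM ether later serves as the ortho-directing group for metalation and as the inductive director of the aryne.

Step 3
Reactants: 3 triisopropyl[3-methoxy-5-(methoxymethoxy)phenoxy]silane; 4 prenyl bromide (1-bromo-3-methylbut-2-ene)
Product: 7 triisopropyl[3-methoxy-5-(methoxymethoxy)-4-(3-methylbut-2-enyl)phenoxy]silane, via aryllithium 5 (not isolated), via arylcopper 6 (not isolated)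
Conditions: n-BuLi, THF, 0 °C; CuBr·SMe2, −78 → −40 °C; 4, −40 °C → rt
Reagents that add atoms: none
Why: Directed ortho-metalation places lithium on the carbon between the MOM and methoxy groups, which cooperate, while the positions beside the bulky non-coordinating TIPS ether stay untouched; transmetalation to copper makes the substitution on prenyl bromide run SN2 at the primary carbon rather than SN2′.

Step 4
Reactants: 7 triisopropyl[3-methoxy-5-(methoxymethoxy)-4-(3-methylbut-2-enyl)phenoxy]silane
Product: 8 3-methoxy-5-(methoxymethoxy)-4-(3-methylbut-2-enyl)phenol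
Conditions: TBAF, THF, 0 °C; aq NH4Cl
Reagents that add atoms: none
Why: Fluoride-mediated cleavage of the aryl silyl ether; the MOM ether and the prenyl group are inert to fluoride.

Step 5
Reactants: 8 3-methoxy-5-(methoxymethoxy)-4-(3-methylbut-2-enyl)phenol
Product: 9 3-methoxy-5-(methoxymethoxy)-4-(3-methylbut-2-enyl)phenyl N-isopropylcarbamate
Conditions: i-PrNCO, Et3N (cat.), CH2Cl2, rt
Reagents that add atoms: isopropyl isocyanate, CC(C)N=C=O
Why: Amine-catalysed addition of the phenol to an isocyanate gives the N-isopropyl carbamate, a strong ortho-directing group that can later be removed under mild amine conditions.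

Step 6
Reactants: 9 3-methoxy-5-(methoxymethoxy)-4-(3-methylbut-2-enyl)phenyl N-isopropylcarbamate
Product: 13 5-methoxy-3-(methoxymethoxy)-4-(3-methylbut-2-enyl)-2-(trimethylsilyl)phenyl N-isopropylcarbamate, via N-silyl carbamate 10 (not isolated), via ortho-lithiated carbamate 11 (not isolated), via C-silylated N-silyl carbamate 12 (not isolated)
Conditions: TBSOTf, TMEDA, Et2O, 0 °C → rt; n-BuLi, TMEDA, −78 °C; TMSCl, −78 °C → rt; aq NaHSO4
Reagents that add atoms: chlorotrimethylsilane, C[Si](C)(C)Cl
Why: Carbamate-directed ortho-metalation after in situ N-silylation, which masks the N–H and blocks elimination to the isocyanate; of the two positions ortho to the carbamate, the one also flanked by the chelating MOM ether is expected to lithiate, because the methoxy group on the other side is the weaker director and its methyl group is pushed towards that position by the neighbouring prenyl group. TMSCl then silylates carbon and the N-silyl group is lost on acidic work-up.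

Step 7
Reactants: 13 5-methoxy-3-(methoxymethoxy)-4-(3-methylbut-2-enyl)-2-(trimethylsilyl)phenyl N-isopropylcarbamate
Product: 15 5-methoxy-3-(methoxymethoxy)-4-(3-methylbut-2-enyl)-2-(trimethylsilyl)phenyl trifluoromethanesulfonate, via silylphenol 14 (not isolated)
Conditions: Et2NH, DBU, MeCN, 40 °C; then PhNTf2, rt
Reagents that add atoms: N-phenylbis(trifluoromethanesulfonimide), O=S(=O)(N(c1ccccc1)S(=O)(=O)C(F)(F)F)C(F)(F)F
Why: Diethylamine with DBU cleaves the N-monoalkyl carbamate by E1cB elimination to the isocyanate, which is trapped as a urea, and the phenoxide is triflated in the same flask; this is the standard end of the carbamate route to ortho-silylaryl triflates.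

Step 8
Reactants: 16 isovanillin (3-hydroxy-4-methoxybenzaldehyde)
Product: 17 3-(allyloxy)-4-methoxybenzaldehyde
Conditions: allyl bromide, K2CO3, DMF, rt
Reagents that add atoms: allyl bromide, C=CCBr
Why: Williamson etherification of the phenol; an allyl ether is chosen for ring B because it withstands TiCl4 in step 10 and the alkoxide and fluoride of step 12, and leaves together with the C3 allyl ether at the end.

Step 9
Reactants: 18 (S)-4-benzyl-1,3-oxazolidine-2-thione; 19 2-(allyloxy)acetic acid
Product: 21 (S)-3-[2-(allyloxy)acetyl]-4-benzyl-1,3-oxazolidine-2-thione, via acid chloride 20 (not isolated)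
Conditions: (COCl)2, DMF (cat.), CH2Cl2, 0 °C → rt; then 18, Et3N, DMAP (cat.), CH2Cl2, 0 °C
Reagents that add atoms: none
Why: N-acylation of the oxazolidinethione by the acid chloride made in situ; the thioimide is the substrate of the titanium aldol and an activated acyl donor for the later methanolysis.

Step 10
Reactants: 21 (S)-3-[2-(allyloxy)acetyl]-4-benzyl-1,3-oxazolidine-2-thione; 17 3-(allyloxy)-4-methoxybenzaldehyde
Product: 23 (S)-3-[(2R,3R)-2-(allyloxy)-3-[3-(allyloxy)-4-methoxyphenyl]-3-hydroxypropanoyl]-4-benzyl-1,3-oxazolidine-2-thione, via chlorotitanium enolate 22 (not isolated)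
Conditions: TiCl4 (1.1 equiv), i-Pr2NEt (1.1 equiv), CH2Cl2, −78 °C; then 17 premixed with TiCl4 (2.5 equiv), −78 °C; aq NH4Cl
Reagents that add atoms: none
Why: Titanium-mediated anti-selective glycolate aldol of an N-glycolyloxazolidinethione: soft enolisation gives the (Z)-enolate 22, which stays chelated to the thiocarbonyl sulfur and is attacked by the TiCl4-bound aldehyde through an open transition state on the face away from the benzyl group. The auxiliary thereby sets the ether-bearing carbon as R, and the open transition state sets the carbinol carbon anti to it, also R.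

Step 11
Reactants: 23 (S)-3-[(2R,3R)-2-(allyloxy)-3-[3-(allyloxy)-4-methoxyphenyl]-3-hydroxypropanoyl]-4-benzyl-1,3-oxazolidine-2-thione
Product: 24 methyl (2R,3R)-2-(allyloxy)-3-[3-(allyloxy)-4-methoxyphenyl]-3-hydroxypropanoate
Conditions: MeOH, imidazole, CH2Cl2, rt
Reagents that add atoms: methanol, CO
Why: Imidazole-catalysed methanolysis of the activated N-acyloxazolidinethione gives the methyl ester under conditions too mild for retro-aldol cleavage or epimerisation, and returns auxiliary 18.

Step 12
Reactants: 24 methyl (2R,3R)-2-(allyloxy)-3-[3-(allyloxy)-4-methoxyphenyl]-3-hydroxypropanoate; 15 5-methoxy-3-(methoxymethoxy)-4-(3-methylbut-2-enyl)-2-(trimethylsilyl)phenyl trifluoromethanesulfonate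
Product: 28 (2R,3R)-3-(allyloxy)-2-[3-(allyloxy)-4-methoxyphenyl]-7-methoxy-5-(methoxymethoxy)-6-(3-methylbut-2-enyl)chroman-4-one, via sodium alkoxide 25 (not isolated), via aryne 26 (not isolated), via arylsodium 27 (not isolated)
Conditions: NaH (1.0 equiv), THF, 0 °C; then 15 (1.3 equiv), KF, 18-crown-6, THF, 0 °C → rt; AcOH
Reagents that add atoms: none
Why: Proposed new method: fluoride attacks the trimethylsilyl group of 15 and triflate leaves, giving aryne 26 whose strained bond joins the future C4a and C8a; the preformed alkoxide 25 adds at C8a, the aryne carbon remote from the inductively withdrawing C5 oxygen, so that the negative charge of 27 develops at C4a beside that oxygen, where it is best stabilised. The aryl anion of 27 then attacks the methyl ester in a 6-exo-trig acyl substitution, which closes ring C and forms the C4 ketone with loss of methoxide. The closest known reaction type is the aryne annulation of ortho-hydroxybenzoate esters to xanthones, in which a phenoxide adds to the aryne and the aryl anion is acylated by the ester; an aliphatic alkoxide carrying a β-ester has not been shown to do this. The alkoxide is preformed because a neutral alcohol would pass its own proton to the aryl anion and stop at the aryl ether. No stereocentre is formed: C2 and C3 come unchanged from the anti hydroxy ester and therefore give the 2,3-trans ring. The step needs regioselective oxygen addition, secured by the methoxymethoxy group flanking C4a, and acylation in preference to proton capture, secured by the absence of O–H donors and by the intramolecular six-membered closure. Low temperature, a modest excess of 15 and a prompt acetic acid quench limit retro-aldol cleavage of 25 and methoxide-induced enolisation of the product at C3.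

Step 13
Reactants: 28 (2R,3R)-3-(allyloxy)-2-[3-(allyloxy)-4-methoxyphenyl]-7-methoxy-5-(methoxymethoxy)-6-(3-methylbut-2-enyl)chroman-4-one
Product: 29 (2R,3R)-7-methoxy-5-(methoxymethoxy)-2-{4-methoxy-3-[(E)-prop-1-enyloxy]phenyl}-6-(3-methylbut-2-enyl)-3-[(E)-prop-1-enyloxy]chroman-4-one
Conditions: [Ir(cod)(PMePh2)2]PF6 (cat., activated with H2, then degassed), THF, rt
Reagents that add atoms: none
Why: Cationic iridium hydride catalysis moves the terminal double bond of both allyl ethers into conjugation with oxygen (allyl to 1-propenyl ether isomerisation); the trisubstituted prenyl double bond does not engage the catalyst, and the neutral medium leaves the C3 stereocentre alone.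

Step 14
Reactants: 29 (2R,3R)-7-methoxy-5-(methoxymethoxy)-2-{4-methoxy-3-[(E)-prop-1-enyloxy]phenyl}-6-(3-methylbut-2-enyl)-3-[(E)-prop-1-enyloxy]chroman-4-one
Product: 30 (2R,3R)-3,5-dihydroxy-2-(3-hydroxy-4-methoxyphenyl)-7-methoxy-6-(3-methylbut-2-enyl)chroman-4-one
Conditions: HCl (1 M in MeOH), 0 °C → rt
Reagents that add atoms: none
Why: Acid-catalysed methanolysis cleaves the two enol ethers and the phenolic MOM acetal in one operation; the conditions are kept dilute and cool because the prenyl group beside the freed C5 hydroxyl can cyclise to a chroman under stronger acid.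

## Compound list

1 | 5-methoxyresorcinol | COc1cc(O)cc(O)c1 | starting material
2 | 3-methoxy-5-(triisopropylsilyloxy)phenol | COc1cc(O)cc(O[Si](C(C)C)(C(C)C)C(C)C)c1 | intermediate
3 | triisopropyl[3-methoxy-5-(methoxymethoxy)phenoxy]silane | COCOc1cc(OC)cc(O[Si](C(C)C)(C(C)C)C(C)C)c1 | intermediate
4 | prenyl bromide | CC(C)=CCBr | starting material
5 | [2-methoxy-6-(methoxymethoxy)-4-(triisopropylsilyloxy)phenyl]lithium (formed in the flask) | COCOc1cc(O[Si](C(C)C)(C(C)C)C(C)C)cc(OC)c1[Li] | intermediate
6 | [2-methoxy-6-(methoxymethoxy)-4-(triisopropylsilyloxy)phenyl]copper (formed in the flask) | COCOc1cc(O[Si](C(C)C)(C(C)C)C(C)C)cc(OC)c1[Cu] | intermediate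
7 | triisopropyl[3-methoxy-5-(methoxymethoxy)-4-(3-methylbut-2-enyl)phenoxy]silane | COCOc1cc(O[Si](C(C)C)(C(C)C)C(C)C)cc(OC)c1CC=C(C)C | intermediate
8 | 3-methoxy-5-(methoxymethoxy)-4-(3-methylbut-2-enyl)phenol | COCOc1cc(O)cc(OC)c1CC=C(C)C | intermediate
9 | 3-methoxy-5-(methoxymethoxy)-4-(3-methylbut-2-enyl)phenyl N-isopropylcarbamate | COCOc1cc(OC(=O)NC(C)C)cc(OC)c1CC=C(C)C | intermediate
10 | 3-methoxy-5-(methoxymethoxy)-4-(3-methylbut-2-enyl)phenyl N-(tert-butyldimethylsilyl)-N-isopropylcarbamate (formed in the flask) | COCOc1cc(OC(=O)N(C(C)C)[Si](C)(C)C(C)(C)C)cc(OC)c1CC=C(C)C | intermediate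
11 | 2-lithio-5-methoxy-3-(methoxymethoxy)-4-(3-methylbut-2-enyl)phenyl N-(tert-butyldimethylsilyl)-N-isopropylcarbamate (formed in the flask) | COCOc1c([Li])c(OC(=O)N(C(C)C)[Si](C)(C)C(C)(C)C)cc(OC)c1CC=C(C)C | intermediate
12 | 5-methoxy-3-(methoxymethoxy)-4-(3-methylbut-2-enyl)-2-(trimethylsilyl)phenyl N-(tert-butyldimethylsilyl)-N-isopropylcarbamate (formed in the flask) | COCOc1c([Si](C)(C)C)c(OC(=O)N(C(C)C)[Si](C)(C)C(C)(C)C)cc(OC)c1CC=C(C)C | intermediate
13 | 5-methoxy-3-(methoxymethoxy)-4-(3-methylbut-2-enyl)-2-(trimethylsilyl)phenyl N-isopropylcarbamate | COCOc1c([Si](C)(C)C)c(OC(=O)NC(C)C)cc(OC)c1CC=C(C)C | intermediate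
14 | 5-methoxy-3-(methoxymethoxy)-4-(3-methylbut-2-enyl)-2-(trimethylsilyl)phenol (formed in the flask) | COCOc1c([Si](C)(C)C)c(O)cc(OC)c1CC=C(C)C | intermediate
15 | 5-methoxy-3-(methoxymethoxy)-4-(3-methylbut-2-enyl)-2-(trimethylsilyl)phenyl trifluoromethanesulfonate | COc1cc(OS(=O)(=O)C(F)(F)F)c([Si](C)(C)C)c(OCOC)c1CC=C(C)C | intermediate
16 | isovanillin | COc1ccc(C=O)cc1O | starting material
17 | 3-(allyloxy)-4-methoxybenzaldehyde | COc1ccc(C=O)cc1OCC=C | intermediate
18 | (S)-4-benzyl-1,3-oxazolidine-2-thione | S=C1N[C@@H](Cc2ccccc2)CO1 | starting material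
19 | 2-(allyloxy)acetic acid | OC(=O)COCC=C | starting material
20 | 2-(allyloxy)acetyl chloride (formed in the flask) | ClC(=O)COCC=C | intermediate
21 | (S)-3-[2-(allyloxy)acetyl]-4-benzyl-1,3-oxazolidine-2-thione | C=CCOCC(=O)N1C(=S)OC[C@@H]1Cc1ccccc1 | intermediate
22 | (Z)-trichlorotitanium enolate of 21 (formed in the flask) | C=CCO/C=C(\O[Ti](Cl)(Cl)Cl)N1C(=S)OC[C@@H]1Cc1ccccc1 | intermediate
23 | (S)-3-[(2R,3R)-2-(allyloxy)-3-[3-(allyloxy)-4-methoxyphenyl]-3-hydroxypropanoyl]-4-benzyl-1,3-oxazolidine-2-thione | COc1ccc([C@H]([C@@H](OCC=C)C(=O)N2C(=S)OC[C@@H]2Cc2ccccc2)O)cc1OCC=C | intermediate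
24 | methyl (2R,3R)-2-(allyloxy)-3-[3-(allyloxy)-4-methoxyphenyl]-3-hydroxypropanoate | COc1ccc([C@H]([C@@H](OCC=C)C(=O)OC)O)cc1OCC=C | intermediate
25 | sodium alkoxide of 24 (formed in the flask) | COc1ccc([C@H]([C@@H](OCC=C)C(=O)OC)[O-])cc1OCC=C.[Na+] | intermediate
26 | 5-methoxy-3-(methoxymethoxy)-4-(3-methylbut-2-enyl)benzyne, triple bond between C1 and C2 (formed in the flask) | COC1=CC#CC(OCOC)=C1CC=C(C)C | intermediate
27 | arylsodium from addition of 25 to 26, sodium on the carbon between the new ether oxygen and the methoxymethoxy group (formed in the flask) | COc1ccc([C@H]([C@@H](OCC=C)C(=O)OC)Oc2cc(OC)c(CC=C(C)C)c(OCOC)c2[Na])cc1OCC=C | intermediate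
28 | (2R,3R)-3-(allyloxy)-2-[3-(allyloxy)-4-methoxyphenyl]-7-methoxy-5-(methoxymethoxy)-6-(3-methylbut-2-enyl)chroman-4-one | COc1ccc([C@H]2Oc3cc(OC)c(CC=C(C)C)c(OCOC)c3C(=O)[C@@H]2OCC=C)cc1OCC=C | intermediate
29 | (2R,3R)-7-methoxy-5-(methoxymethoxy)-2-{4-methoxy-3-[(E)-prop-1-enyloxy]phenyl}-6-(3-methylbut-2-enyl)-3-[(E)-prop-1-enyloxy]chroman-4-one | COc1ccc([C@H]2Oc3cc(OC)c(CC=C(C)C)c(OCOC)c3C(=O)[C@@H]2O/C=C/C)cc1O/C=C/C | intermediate
30 | (2R,3R)-3,5-dihydroxy-2-(3-hydroxy-4-methoxyphenyl)-7-methoxy-6-(3-methylbut-2-enyl)chroman-4-one | COc1ccc([C@H]2Oc3cc(OC)c(CC=C(C)C)c(O)c3C(=O)[C@@H]2O)cc1O | target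

## Step count and least certain steps

Total step count: 14. Longest linear sequence: 10 steps (steps 1 to 7, then 12 to 14); the ring B arm contributes 4 steps (8 to 11) before the union.

**Step 12 (key step, proposed new method).**
- Retro-aldol fragmentation of alkoxide 25 before it meets the aryne, since sodium aldolates of electron-rich benzaldehydes revert readily.
- Proton capture by the aryl anion 27 ahead of cyclisation, which stops at the open aryl ether.
- Enolisation of the product at C3 by the methoxide released, leading to epimerisation or to opening of ring C.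
- Attack of the alkoxide at silicon or at the sulfonyl sulfur of 15 in place of addition to the aryne.

Fallback (known chemistry; ring C is closed at O1–C2 instead): it sets out from carbamate 9, aldehyde 17 and acid 19 and comes back at 28. Acid chloride 20 acylates (R)-4-benzyl-1,3-oxazolidin-2-one (n-BuLi, THF) to give (R)-3-[2-(allyloxy)acetyl]-4-benzyl-1,3-oxazolidin-2-one F1. An Evans syn aldol with 17 (Bu2BOTf, Et3N, CH2Cl2) gives (R)-4-benzyl-3-[(2R,3S)-2-(allyloxy)-3-[3-(allyloxy)-4-methoxyphenyl]-3-hydroxypropanoyl]-1,3-oxazolidin-2-one F2. Transamination (MeONHMe·HCl, AlMe3) gives (2R,3S)-2-(allyloxy)-3-[3-(allyloxy)-4-methoxyphenyl]-3-hydroxy-N-methoxy-N-methylpropanamide F3. The ortho-lithiated carbamate 11, generated from 9 as in step 6, is added to the magnesium alkoxide of F3 (i-PrMgCl); aqueous work-up gives 2-[(2R,3S)-2-(allyloxy)-3-[3-(allyloxy)-4-methoxyphenyl]-3-hydroxypropanoyl]-5-methoxy-3-(methoxymethoxy)-4-(3-methylbut-2-enyl)phenyl N-isopropylcarbamate F4. Et2NH and DBU free the phenol to give (2R,3S)-2-(allyloxy)-3-[3-(allyloxy)-4-methoxyphenyl]-3-hydroxy-1-[2-hydroxy-4-methoxy-6-(methoxymethoxy)-5-(3-methylbut-2-enyl)phenyl]propan-1-one F5. A Mitsunobu etherification (PPh3, DIAD, THF) then closes ring C with inversion at the benzylic carbinol, turning the syn (3S) carbinol into the 2R centre of 28.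

**Step 10.**
- Insufficient anti selectivity, or a facial sense opposite to the one assumed.
- Ionisation of the electron-rich benzylic titanium alkoxide under excess TiCl4, with loss of the carbinol configuration.
- Lewis-acid cleavage of the aryl allyl ether.

Fallback: it sets out from aldehyde 17, passes through F1 and the syn adduct F2 described above, and comes back at 24. Methanolysis of F2 (MeOMgBr, MeOH, 0 °C) gives methyl (2R,3S)-2-(allyloxy)-3-[3-(allyloxy)-4-methoxyphenyl]-3-hydroxypropanoate F6. Mitsunobu inversion of the carbinol with 4-nitrobenzoic acid (PPh3, DIAD) gives methyl (2R,3R)-2-(allyloxy)-3-[3-(allyloxy)-4-methoxyphenyl]-3-(4-nitrobenzoyloxy)propanoate F7. Mild methanolysis (K2CO3, MeOH, 0 °C) removes the nitrobenzoate and gives 24. Absolute and relative configuration then rest on the boron syn aldol and on an SN2 inversion rather than on the titanium anti aldol.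

**Step 6.**
- Lithiation at the other position ortho to the carbamate (between carbamate and methoxy).
- Lateral deprotonation of the benzylic and allylic CH2 of the prenyl group, which is flanked by two ring oxygens.
- Attack of the silyl triflate on the MOM acetal during N-silylation.

Fallback: it sets out from phenol 8 and comes back at 28. Silylation (TESCl, imidazole) gives triethyl[3-methoxy-5-(methoxymethoxy)-4-(3-methylbut-2-enyl)phenoxy]silane F8. Lithiation with s-BuLi and TMEDA (THF, −78 → 0 °C) is then directed by the MOM ether alone, whose only free ortho position is the desired carbon; a 1,3 oxygen-to-carbon silyl shift follows and work-up gives 5-methoxy-3-(methoxymethoxy)-4-(3-methylbut-2-enyl)-2-(triethylsilyl)phenol F9. Triflation (PhNTf2, Et3N) gives 5-methoxy-3-(methoxymethoxy)-4-(3-methylbut-2-enyl)-2-(triethylsilyl)phenyl trifluoromethanesulfonate F10. F10 replaces 15 in step 12, passes through the same aryne 26 and gives 28.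

**Step 14.**
- Acid-promoted addition of the freed C5 hydroxyl to the prenyl double bond (chroman formation), or addition of HCl to that double bond, while the last acetal is still being cleaved.

Fallback: it sets out from 29 and comes back at 30, separating the cleavages and avoiding protic acid for the acetal. Hydrolysis of the two enol ethers with PPTS in aqueous acetone at rt gives (2R,3R)-3-hydroxy-2-(3-hydroxy-4-methoxyphenyl)-7-methoxy-5-(methoxymethoxy)-6-(3-methylbut-2-enyl)chroman-4-one F11. The remaining MOM ether, activated by chelation to the neighbouring carbonyl, is then removed with ZnBr2 and n-PrSH in CH2Cl2 at 0 °C to give 30.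

## Further compounds

F1 | step 12 | (R)-3-[2-(allyloxy)acetyl]-4-benzyl-1,3-oxazolidin-2-one | C=CCOCC(=O)N1C(=O)OC[C@H]1Cc1ccccc1
F2 | step 12 | (R)-4-benzyl-3-[(2R,3S)-2-(allyloxy)-3-[3-(allyloxy)-4-methoxyphenyl]-3-hydroxypropanoyl]-1,3-oxazolidin-2-one | COc1ccc([C@@H]([C@@H](OCC=C)C(=O)N2C(=O)OC[C@H]2Cc2ccccc2)O)cc1OCC=C
F3 | step 12 | (2R,3S)-2-(allyloxy)-3-[3-(allyloxy)-4-methoxyphenyl]-3-hydroxy-N-methoxy-N-methylpropanamide | COc1ccc([C@@H]([C@@H](OCC=C)C(=O)N(C)OC)O)cc1OCC=C
F4 | step 12 | 2-[(2R,3S)-2-(allyloxy)-3-[3-(allyloxy)-4-methoxyphenyl]-3-hydroxypropanoyl]-5-methoxy-3-(methoxymethoxy)-4-(3-methylbut-2-enyl)phenyl N-isopropylcarbamate | COc1ccc([C@@H]([C@@H](OCC=C)C(=O)c2c(OC(=O)NC(C)C)cc(OC)c(CC=C(C)C)c2OCOC)O)cc1OCC=C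
F5 | step 12 | (2R,3S)-2-(allyloxy)-3-[3-(allyloxy)-4-methoxyphenyl]-3-hydroxy-1-[2-hydroxy-4-methoxy-6-(methoxymethoxy)-5-(3-methylbut-2-enyl)phenyl]propan-1-one | COc1ccc([C@@H]([C@@H](OCC=C)C(=O)c2c(O)cc(OC)c(CC=C(C)C)c2OCOC)O)cc1OCC=C
F6 | step 10 | methyl (2R,3S)-2-(allyloxy)-3-[3-(allyloxy)-4-methoxyphenyl]-3-hydroxypropanoate | COc1ccc([C@@H]([C@@H](OCC=C)C(=O)OC)O)cc1OCC=C
F7 | step 10 | methyl (2R,3R)-2-(allyloxy)-3-[3-(allyloxy)-4-methoxyphenyl]-3-(4-nitrobenzoyloxy)propanoate | COc1ccc([C@H]([C@@H](OCC=C)C(=O)OC)OC(=O)c2ccc([N+](=O)[O-])cc2)cc1OCC=C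
F8 | step 6 | triethyl[3-methoxy-5-(methoxymethoxy)-4-(3-methylbut-2-enyl)phenoxy]silane | CC[Si](CC)(CC)Oc1cc(OC)c(CC=C(C)C)c(OCOC)c1
F9 | step 6 | 5-methoxy-3-(methoxymethoxy)-4-(3-methylbut-2-enyl)-2-(triethylsilyl)phenol | COc1cc(O)c([Si](CC)(CC)CC)c(OCOC)c1CC=C(C)C
F10 | step 6 | 5-methoxy-3-(methoxymethoxy)-4-(3-methylbut-2-enyl)-2-(triethylsilyl)phenyl trifluoromethanesulfonate | COc1cc(OS(=O)(=O)C(F)(F)F)c([Si](CC)(CC)CC)c(OCOC)c1CC=C(C)C
F11 | step 14 | (2R,3R)-3-hydroxy-2-(3-hydroxy-4-methoxyphenyl)-7-methoxy-5-(methoxymethoxy)-6-(3-methylbut-2-enyl)chroman-4-one | COc1ccc([C@H]2Oc3cc(OC)c(CC=C(C)C)c(OCOC)c3C(=O)[C@@H]2O)cc1O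
A1 | alternative 1 | (2S)-5,7-dihydroxy-2-[4-methoxy-3-(methoxymethoxy)phenyl]-6-(3-methylbut-2-enyl)chroman-4-one | COc1ccc([C@H]2Oc3cc(O)c(CC=C(C)C)c(O)c3C(=O)C2)cc1OCOC
A2 | alternative 1 | 2-(3-methylbut-2-enyl)propanedioyl dichloride | CC(C)=CCC(C(=O)Cl)C(=O)Cl
A3 | alternative 1 | (2S)-2-[4-methoxy-3-(methoxymethoxy)phenyl]-6-methyl-2,3-dihydro-4H-pyran-4-one | COc1ccc([C@@H]2CC(=O)C=C(C)O2)cc1OCOC
A4 | alternative 2 | (2R,3S,4S)-7-methoxy-5-(methoxymethoxy)-2-[4-methoxy-3-(methoxymethoxy)phenyl]-6-(3-methylbut-2-enyl)chromane-3,4-diol | COc1ccc([C@H]2Oc3cc(OC)c(CC=C(C)C)c(OCOC)c3[C@H](O)[C@@H]2O)cc1OCOC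
A5 | alternative 2 | 2-{(1R)-1-[4-methoxy-3-(methoxymethoxy)phenyl]-2-oxoethoxy}-4-methoxy-6-(methoxymethoxy)-5-(3-methylbut-2-enyl)benzaldehyde | COc1ccc([C@H](C=O)Oc2cc(OC)c(CC=C(C)C)c(OCOC)c2C=O)cc1OCOC
A6 | alternative 3 | (2R,3R)-7-methoxy-3,5-bis(methoxymethoxy)-2-[4-methoxy-3-(methoxymethoxy)phenyl]-6-(3-methylbut-2-enyl)chroman-4-one | COc1ccc([C@H]2Oc3cc(OC)c(CC=C(C)C)c(OCOC)c3C(=O)[C@@H]2OCOC)cc1OCOC
A7 | alternative 3 | tributyl{(1S,2R)-2-[2-iodo-5-methoxy-3-(methoxymethoxy)-4-(3-methylbut-2-enyl)phenoxy]-1-(methoxymethoxy)-2-[4-methoxy-3-(methoxymethoxy)phenyl]ethyl}stannane | COc1ccc([C@H]([C@@H](OCOC)[Sn](CCCC)(CCCC)CCCC)Oc2cc(OC)c(CC=C(C)C)c(OCOC)c2I)cc1OCOC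
A8 | alternative 3 | carbon monoxide | [C-]#[O+]
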